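**Assumption:** the target has no stereocentre, so "single enantiomer" is read as the single (E)-alkene isomer. 1,2,4,5-Tetramethoxybenzene, 1,12-dibromododecane and trans-2-heptenyl acetate are taken as catalogue chemicals.

## Retrosynthetic overview

- The dihydroxyquinone comes from vinylogous-ester hydrolysis of the 2,5-dimethoxyquinone, which comes from CAN oxidative demethylation of a hexasubstituted 1,2,4,5-tetramethoxybenzene.
- The side chain is cut at C12'–C13' (sp3–sp3): a Cu-catalysed coupling of an ω-aryl-dodecyl Grignard with (E)-hept-2-enyl acetate, which brings the E-alkene in ready-made.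
- The aryl–C1' bond comes from alkylation of lithiated tetramethoxytoluene with 1,12-dibromododecane, and the aryl–CH3 bond from lithiation/methylation of 1,2,4,5-tetramethoxybenzene.
- No ring is formed: the single six-membered carbocycle is bought and only oxidised to the quinone at the end.

## Route

Step 1
Reactants: 1 1,2,4,5-tetramethoxybenzene
Product: 3 1,2,4,5-tetramethoxy-3-methylbenzene, via aryllithium 2 (not isolated)
Conditions: n-BuLi (1.1 equiv), THF, 0 °C → rt, 1 h; then MeI (1.5 equiv), 0 °C → rt
Reagents that add atoms: iodomethane, CI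
Why: Directed ortho-lithiation removes a ring C–H flanked by two OMe groups and the aryllithium is methylated by SN2 on MeI; no stereocentre is formed.

Step 2
Reactants: 3 1,2,4,5-tetramethoxy-3-methylbenzene; 4 1,12-dibromododecane
Product: 6 1-(12-bromododecyl)-2,3,5,6-tetramethoxy-4-methylbenzene, via aryllithium 5 (not isolated)
Conditions: n-BuLi (1.1 equiv), THF, 0 °C → rt, 1 h; then cannulated into 4 (4 equiv), THF–DMPU, −20 °C → rt (excess 4 recovered)
Reagents that add atoms: none
Why: A second directed ortho-lithiation at the only remaining ring C–H is followed by SN2 alkylation of the aryllithium on the primary dibromide, with the fourfold excess and inverse addition holding it at mono-substitution; no stereocentre is formed.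

Step 3
Reactants: 6 1-(12-bromododecyl)-2,3,5,6-tetramethoxy-4-methylbenzene; 7 (E)-hept-2-en-1-yl acetate
Product: 9 1,2,4,5-tetramethoxy-3-methyl-6-[(E)-nonadec-14-en-1-yl]benzene, via Grignard reagent 8 (not isolated)
Conditions: Mg (1.5 equiv, I2-activated), THF, 45 °C; then added rapidly to 7 (1.2 equiv), Li2CuCl4 (3 mol %), THF, −30 → 0 °C; aq NH4Cl
Reagents that add atoms: none
Why: In this Kochi–Schlosser-type Cu-catalysed Grignard/allylic acetate coupling, Li2CuCl4 with fast Grignard addition at low temperature favours α (SN2) substitution at the primary allylic carbon, so the pre-formed (E)-alkene of 7 is carried into 9 unchanged and no new stereo element is created.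

Step 4
Reactants: 9 1,2,4,5-tetramethoxy-3-methyl-6-[(E)-nonadec-14-en-1-yl]benzene
Product: 10 2,5-dimethoxy-3-methyl-6-[(E)-nonadec-14-en-1-yl]cyclohexa-2,5-diene-1,4-dione
Conditions: CAN (2.5 equiv), MeCN–CH2Cl2–H2O, 0 °C, 20 min
Reagents that add atoms: water, O
Why: CAN oxidative demethylation (two one-electron oxidations, water attack at two para OMe-bearing carbons, loss of 2 MeOH) gives the dimethoxy-p-quinone while the isolated alkene is untouched at 0 °C; any isomeric 4,5-dimethoxy-o-quinone co-formed converges on the same product in step 5.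

Step 5
Reactants: 10 2,5-dimethoxy-3-methyl-6-[(E)-nonadec-14-en-1-yl]cyclohexa-2,5-diene-1,4-dione
Product: 12 2,5-dihydroxy-3-methyl-6-[(E)-nonadec-14-en-1-yl]cyclohexa-2,5-diene-1,4-dione (target), via disodium quinonate 11 (not isolated)
Conditions: 2 M aq NaOH, EtOH–THF, 65 °C, 2 h; then 2 M HCl to pH 1, 0 °C
Reagents that add atoms: sodium hydroxide, [Na+].[OH-]
Why: Both OMe groups are vinylogous esters, so hydroxide displaces them by conjugate addition–elimination (vinylogous saponification) to the disodium quinonate, which HCl protonates to the dihydroxyquinone; the remote E-alkene is inert to these conditions.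

## Compound list

1 | 1,2,4,5-tetramethoxybenzene | COc1cc(OC)c(OC)cc1OC | starting material
2 | (2,3,5,6-tetramethoxyphenyl)lithium (formed in situ) | [Li]c1c(OC)c(OC)cc(OC)c1OC | intermediate
3 | 1,2,4,5-tetramethoxy-3-methylbenzene | Cc1c(OC)c(OC)cc(OC)c1OC | intermediate
4 | 1,12-dibromododecane | BrCCCCCCCCCCCCBr | starting material
5 | (2,3,5,6-tetramethoxy-4-methylphenyl)lithium (formed in situ) | [Li]c1c(OC)c(OC)c(C)c(OC)c1OC | intermediate
6 | 1-(12-bromododecyl)-2,3,5,6-tetramethoxy-4-methylbenzene | Cc1c(OC)c(OC)c(CCCCCCCCCCCCBr)c(OC)c1OC | intermediate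
7 | (E)-hept-2-en-1-yl acetate | CCCC/C=C/COC(C)=O | starting material
8 | [12-(2,3,5,6-tetramethoxy-4-methylphenyl)dodecyl]magnesium bromide (formed in situ) | Cc1c(OC)c(OC)c(CCCCCCCCCCCC[Mg]Br)c(OC)c1OC | intermediate
9 | 1,2,4,5-tetramethoxy-3-methyl-6-[(E)-nonadec-14-en-1-yl]benzene | Cc1c(OC)c(OC)c(CCCCCCCCCCCCC/C=C/CCCC)c(OC)c1OC | intermediate
10 | 2,5-dimethoxy-3-methyl-6-[(E)-nonadec-14-en-1-yl]cyclohexa-2,5-diene-1,4-dione | CCCC/C=C/CCCCCCCCCCCCCC1=C(OC)C(=O)C(C)=C(OC)C1=O | intermediate
11 | disodium 3-methyl-6-[(E)-nonadec-14-en-1-yl]-2,5-dioxidocyclohexa-2,5-diene-1,4-dione (formed in situ) | [Na+].[Na+].CCCC/C=C/CCCCCCCCCCCCCC1=C([O-])C(=O)C(C)=C([O-])C1=O | intermediate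
12 | 2,5-dihydroxy-3-methyl-6-[(E)-nonadec-14-en-1-yl]cyclohexa-2,5-diene-1,4-dione | CCCC/C=C/CCCCCCCCCCCCCC1=C(O)C(=O)C(C)=C(O)C1=O | target

## Summary

Total step count: 5. Longest linear sequence: 5 steps (1 → 3 → 6 → 9 → 10 → 12).

## Steps most likely to fail, with fallbacks

**Step 3** is the main risk: α- versus γ-attack on the allylic acetate, Wurtz dimer, and Grignard attack on the acetate carbonyl. The branched γ-isomer would need AgNO3–silica chromatography to remove. The fallback sets out from 3 and comes back at 9, building the whole C19 chain separately and setting the alkene by dissolving-metal reduction. Hex-1-yne is lithiated with n-BuLi to hex-1-yn-1-yllithium F1. A 2.2-equiv portion of it alkylates commercial 13-bromotridecan-1-ol in THF–DMPU to give nonadec-14-yn-1-ol F2. Li in NH3(l)–THF at −33 °C reduces the alkyne by anti addition to (E)-nonadec-14-en-1-ol F3. CBr4/PPh3 converts the alcohol to (E)-19-bromononadec-5-ene F4. This bromide alkylates aryllithium 5 (made from 3 as in step 2) to give 9 directly, replacing steps 2 and 3.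

**Step 2** relies on statistical mono-substitution of a symmetrical dibromide, with bis-arylation and E2 as side reactions. The fallback sets out from 3 and comes back at 6, making the aryl–alkyl bond by cross-coupling instead of SN2. NBS in MeCN brominates the last ring position of 3 to give 1-bromo-2,3,5,6-tetramethoxy-4-methylbenzene F5. Commercial 12-bromododec-1-ene is hydroborated with 9-BBN to 9-(12-bromododecyl)-9-borabicyclo[3.3.1]nonane F6. A B-alkyl Suzuki–Miyaura coupling (Pd(OAc)2/SPhos, K3PO4, THF–H2O, 60 °C) of F5 with F6 gives 6, with the aryl C–Br bond reacting and the primary alkyl bromide a spectator.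

**Step 4** may give o-/p-quinone mixtures, nitrated or over-oxidised by-products, and suffers from poor solubility of the lipophilic substrate. The fallback sets out from 9 and comes back at 12, deprotecting first and oxidising second. BBr3 in CH2Cl2 (−78 → 0 °C, cold NaHCO3 quench to spare the alkene) removes all four methyl groups to give 3-methyl-6-[(E)-nonadec-14-en-1-yl]benzene-1,2,4,5-tetrol F7. This air-sensitive tetrol is oxidised by O2 (air, aq NaHCO3/EtOAc) to 12, skipping 10 and step 5.

## Further compounds

F1 | step 3 | hex-1-yn-1-yllithium | CCCCC#C[Li]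
F2 | step 3 | nonadec-14-yn-1-ol | CCCCC#CCCCCCCCCCCCCCO
F3 | step 3 | (E)-nonadec-14-en-1-ol | CCCC/C=C/CCCCCCCCCCCCCO
F4 | step 3 | (E)-19-bromononadec-5-ene | CCCC/C=C/CCCCCCCCCCCCCBr
F5 | step 2 | 1-bromo-2,3,5,6-tetramethoxy-4-methylbenzene | Cc1c(OC)c(OC)c(Br)c(OC)c1OC
F6 | step 2 | 9-(12-bromododecyl)-9-borabicyclo[3.3.1]nonane | BrCCCCCCCCCCCCB1C2CCCC1CCC2
F7 | step 4 | 3-methyl-6-[(E)-nonadec-14-en-1-yl]benzene-1,2,4,5-tetrol | CCCC/C=C/CCCCCCCCCCCCCc1c(O)c(O)c(C)c(O)c1O
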